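**Plan**

- Retrosynthesis first cuts the two depside C(=O)–OAr bonds (ring B acyl to ring C oxygen, then ring A acyl to ring B oxygen). This gives benzyl orsellinate (ring C), orsellinaldehyde as a masked ring B acid, and a ring A acid.
- Ring A (C1 carboxyl, C2/C4 OH, C5 OMe, C6 CH3) is then dearomatized to a 2,4-dioxocyclohexane-1-carboxylate and opened at C3–C4 (Claisen), C5–C6 (Michael) and C1=C6 (Knoevenagel).
- Enabling feature: the C2 and C4 phenol carbons of ring A are the carbonyls of a cyclohexane-1,3-dione. The adjacent C5–OMe and C6–CH3, hard to place on an arene, can therefore be set as ordinary sp3 carbons of an open chain before the ring exists.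
- Forward: chain assembly (steps 1–3), closure of ring A (step 4), aromatization and protection (steps 5–8). Ring B and then ring C are attached by mixed-anhydride esterification, and all benzyl groups are removed at the end.
- Stereochemistry: the target is achiral. The sp3 centres of the open-chain and cyclohexanedione intermediates are carried as mixtures and vanish on aromatization.

Key step: step 4

Assumption: compounds 1, 2, 4, 14 and 18 and all reagents are taken as purchasable; ring A is numbered C1 (ring carbon bearing the carboxyl) to C6 (ring carbon bearing the methyl group) throughout.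

**Route**

Step 1
Reactants: 1 methyl acetoacetate; 2 acetaldehyde
Product: 3 methyl 2-acetylbut-2-enoate (E/Z mixture)
Conditions: TiCl4, pyridine, THF, 0 °C → rt
Reagents that add atoms: none
Why: Knoevenagel condensation under TiCl4/pyridine should stop at the mono-alkylidene stage with an enolizable aliphatic aldehyde and avoid the bis-acetoacetate adduct that amine catalysis favours; the alkene geometry is irrelevant.

Step 2
Reactants: 4 methyl methoxyacetate
Product: 5 [(1,2-dimethoxyethenyl)oxy]trimethylsilane (E/Z mixture)
Conditions: LiN(iPr)2, THF, −78 °C; Me3SiCl, −78 °C → rt; distillation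
Reagents that add atoms: chlorotrimethylsilane, C[Si](C)(C)Cl
Why: Kinetic ester enolization followed by O-silylation is the standard preparation of silyl ketene acetals, and the alkoxy-substituted enolate is trapped on oxygen by the hard silyl chloride.

Step 3
Reactants: 3 methyl 2-acetylbut-2-enoate; 5 [(1,2-dimethoxyethenyl)oxy]trimethylsilane
Product: 7 dimethyl 2-acetyl-4-methoxy-3-methylpentanedioate (diastereomer mixture), via trimethylsilyl enol ether 6 (not isolated)
Conditions: Sc(OTf)3 (5 mol %), CH2Cl2, −78 → 0 °C; then 1 M HCl, THF, rt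
Reagents that add atoms: none
Why: Mukaiyama–Michael addition, in which the chelating alkylidene β-keto ester is a doubly activated acceptor for the silyl ketene acetal and the future C5–C6 bond of ring A is formed; the new sp3 centres arise without control, which is harmless because all are erased on aromatization.

Step 4
Reactants: 7 dimethyl 2-acetyl-4-methoxy-3-methylpentanedioate
Product: 9 methyl 5-methoxy-6-methyl-2,4-dioxocyclohexane-1-carboxylate (diastereomer mixture), via sodium dione enolate 8 (not isolated)
Conditions: NaOMe (2.5 equiv), MeOH, reflux; then cold 1 M HCl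
Reagents that add atoms: none
Why: Methoxide deprotonates the acetoacetate carbon and, in equilibrium, the acetyl methyl group; the methyl ketone enolate adds to the methoxyacetate-derived ester carbonyl and expels methoxide, forming the C3–C4 bond of ring A. This is an intramolecular Claisen (Dieckmann-type) condensation of a δ-keto ester, the reaction type that turns acetoacetate–crotonate Michael adducts into dihydroresorcylates. The six-membered carbocycle closes in the 6-exo-trig mode. No new stereocentre is created, and the three existing sp3 centres (C1, C5, C6) need no control because they disappear on aromatization. The step needs regioselective use of the methyl ketone enolate, which ring size secures because the more abundant acetoacetate enolate could only close a four-membered ring; matching methoxide to the methyl esters makes ester exchange invisible. Deprotonation of the product to the stabilized dione enolate 8 should pull the equilibrium forward and outpace retro-Michael or retro-Claisen cleavage.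

Step 5
Reactants: 9 methyl 5-methoxy-6-methyl-2,4-dioxocyclohexane-1-carboxylate
Product: 10 methyl 3-bromo-2,4-dihydroxy-5-methoxy-6-methylbenzoate
Conditions: Br2 (2.1 equiv), AcOH, rt
Reagents that add atoms: bromine, BrBr
Why: Bromination–dehydrobromination is the classical aromatization of 2,4-dioxocyclohexanecarboxylates: α-bromination of the enolized dione and loss of HBr towards C6 should give the resorcylate, whose only free ring position (C3) takes up the second bromine, while no enolate of 9 is placed to expel the C5 methoxy group.

Step 6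
Reactants: 10 methyl 3-bromo-2,4-dihydroxy-5-methoxy-6-methylbenzoate
Product: 11 methyl 2,4-dihydroxy-5-methoxy-6-methylbenzoate
Conditions: H2 (1 atm), 10% Pd/C, NaOAc, MeOH, rt
Reagents that add atoms: none
Why: Catalytic hydrogenolysis of an aryl bromide in the presence of an acid scavenger is routine and should leave the ester, the methoxy group and the phenols untouched.

Step 7
Reactants: 11 methyl 2,4-dihydroxy-5-methoxy-6-methylbenzoate
Product: 12 methyl 2,4-bis(benzyloxy)-5-methoxy-6-methylbenzoate
Conditions: BnBr (2.5 equiv), K2CO3, DMF, 60 °C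
Reagents that add atoms: benzyl bromide, BrCc1ccccc1
Why: Williamson ether synthesis, in which warming in DMF overcomes the hydrogen bond of the C2 phenol to the ester so that both phenols should be benzylated.

Step 8
Reactants: 12 methyl 2,4-bis(benzyloxy)-5-methoxy-6-methylbenzoate
Product: 13 2,4-bis(benzyloxy)-5-methoxy-6-methylbenzoic acid
Conditions: KOH, DMSO/H2O, 90 °C; then cold dilute HCl
Reagents that add atoms: potassium hydroxide, [K+].[OH-]
Why: Saponification of the di-ortho-substituted benzoate calls for poorly solvated hydroxide in aqueous DMSO, conditions under which aryl benzyl and methyl ethers are inert, and cold acidification should avoid protodecarboxylation.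

Step 9
Reactants: 13 2,4-bis(benzyloxy)-5-methoxy-6-methylbenzoic acid; 14 2,4-dihydroxy-6-methylbenzaldehyde
Product: 16 4-formyl-3-hydroxy-5-methylphenyl 2,4-bis(benzyloxy)-5-methoxy-6-methylbenzoate, via acyl trifluoroacetate 15 (not isolated)
Conditions: (CF3CO)2O, toluene, rt
Reagents that add atoms: none
Why: Mixed-anhydride esterification, the standard way of forging depside bonds: the hindered acid is activated in situ as its acyl trifluoroacetate and should acylate the free C4 phenol of the aldehyde, whose C2 phenol is tied up in a hydrogen bond to the formyl group.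

Step 10
Reactants: 16 4-formyl-3-hydroxy-5-methylphenyl 2,4-bis(benzyloxy)-5-methoxy-6-methylbenzoate
Product: 17 4-{[2,4-bis(benzyloxy)-5-methoxy-6-methylbenzoyl]oxy}-2-hydroxy-6-methylbenzoic acid
Conditions: NaClO2, NaH2PO4, 2-methyl-2-butene, t-BuOH/THF/H2O, rt
Reagents that add atoms: sodium chlorite, [Na+].[O-]Cl=O
Why: Pinnick oxidation should convert the aryl aldehyde into the acid under buffered, mildly acidic conditions that spare the aryl ester and the benzyl ethers, with the alkene scavenging hypochlorous acid.

Step 11
Reactants: 18 orsellinic acid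
Product: 19 benzyl 2,4-dihydroxy-6-methylbenzoate
Conditions: BnBr (1.05 equiv), KHCO3, DMF, rt
Reagents that add atoms: benzyl bromide, BrCc1ccccc1
Why: With hydrogen carbonate only the carboxyl group is ionized, so SN2 alkylation should give the benzyl ester with both phenols free, and the mild temperature avoids decarboxylation.

Step 12
Reactants: 17 4-{[2,4-bis(benzyloxy)-5-methoxy-6-methylbenzoyl]oxy}-2-hydroxy-6-methylbenzoic acid; 19 benzyl 2,4-dihydroxy-6-methylbenzoate
Product: 21 benzyl 4-({4-[(2,4-bis(benzyloxy)-5-methoxy-6-methylbenzoyl)oxy]-2-hydroxy-6-methylbenzoyl}oxy)-2-hydroxy-6-methylbenzoate, via acyl trifluoroacetate 20 (not isolated)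
Conditions: (CF3CO)2O, toluene, rt
Reagents that add atoms: none
Why: Second mixed-anhydride esterification, in which the ortho-hydroxy acid is activated as its acyl trifluoroacetate and should be captured by the C4 phenol of the benzyl ester, whose C2 phenol is chelated to the ester carbonyl, while the existing aryl ester is stable to trifluoroacetic acid.

Step 13
Reactants: 21 benzyl 4-({4-[(2,4-bis(benzyloxy)-5-methoxy-6-methylbenzoyl)oxy]-2-hydroxy-6-methylbenzoyl}oxy)-2-hydroxy-6-methylbenzoate
Product: 22 4-({4-[(2,4-dihydroxy-5-methoxy-6-methylbenzoyl)oxy]-2-hydroxy-6-methylbenzoyl}oxy)-2-hydroxy-6-methylbenzoic acid (target)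
Conditions: H2 (1 atm), 10% Pd/C, EtOAc, rt
Reagents that add atoms: none
Why: Hydrogenolysis should remove the benzyl ester and both benzyl ethers in one operation under neutral conditions that do not touch the two depside esters.

**Compound list**

1 | methyl acetoacetate | CC(=O)CC(=O)OC | starting material
2 | acetaldehyde | CC=O | starting material
3 | methyl 2-acetylbut-2-enoate (E/Z mixture) | CC=C(C(C)=O)C(=O)OC | intermediate
4 | methyl methoxyacetate | COCC(=O)OC | starting material
5 | [(1,2-dimethoxyethenyl)oxy]trimethylsilane (E/Z mixture) | COC=C(OC)O[Si](C)(C)C | intermediate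
6 | dimethyl 4-methoxy-3-methyl-2-[1-(trimethylsilyloxy)ethylidene]pentanedioate (isomer mixture, not isolated) | COC(=O)C(OC)C(C)C(C(=O)OC)=C(C)O[Si](C)(C)C | intermediate
7 | dimethyl 2-acetyl-4-methoxy-3-methylpentanedioate (diastereomer mixture) | COC(=O)C(OC)C(C)C(C(C)=O)C(=O)OC | intermediate
8 | sodium 6-methoxy-4-(methoxycarbonyl)-5-methyl-3-oxocyclohex-1-en-1-olate (diastereomer mixture, not isolated) | COC1C(C)C(C(=O)OC)C(=O)C=C1[O-].[Na+] | intermediate
9 | methyl 5-methoxy-6-methyl-2,4-dioxocyclohexane-1-carboxylate (diastereomer and tautomer mixture) | COC1C(C)C(C(=O)OC)C(=O)CC1=O | intermediate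
10 | methyl 3-bromo-2,4-dihydroxy-5-methoxy-6-methylbenzoate | COC(=O)c1c(C)c(OC)c(O)c(Br)c1O | intermediate
11 | methyl 2,4-dihydroxy-5-methoxy-6-methylbenzoate | COC(=O)c1c(C)c(OC)c(O)cc1O | intermediate
12 | methyl 2,4-bis(benzyloxy)-5-methoxy-6-methylbenzoate | COC(=O)c1c(C)c(OC)c(OCc2ccccc2)cc1OCc1ccccc1 | intermediate
13 | 2,4-bis(benzyloxy)-5-methoxy-6-methylbenzoic acid | OC(=O)c1c(C)c(OC)c(OCc2ccccc2)cc1OCc1ccccc1 | intermediate
14 | 2,4-dihydroxy-6-methylbenzaldehyde (orsellinaldehyde) | Cc1cc(O)cc(O)c1C=O | starting material
15 | 2,4-bis(benzyloxy)-5-methoxy-6-methylbenzoic trifluoroacetic anhydride (not isolated) | FC(F)(F)C(=O)OC(=O)c1c(C)c(OC)c(OCc2ccccc2)cc1OCc1ccccc1 | intermediate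
16 | 4-formyl-3-hydroxy-5-methylphenyl 2,4-bis(benzyloxy)-5-methoxy-6-methylbenzoate | Cc1cc(OC(=O)c2c(C)c(OC)c(OCc3ccccc3)cc2OCc2ccccc2)cc(O)c1C=O | intermediate
17 | 4-{[2,4-bis(benzyloxy)-5-methoxy-6-methylbenzoyl]oxy}-2-hydroxy-6-methylbenzoic acid | Cc1cc(OC(=O)c2c(C)c(OC)c(OCc3ccccc3)cc2OCc2ccccc2)cc(O)c1C(=O)O | intermediate
18 | orsellinic acid (2,4-dihydroxy-6-methylbenzoic acid) | Cc1cc(O)cc(O)c1C(=O)O | starting material
19 | benzyl 2,4-dihydroxy-6-methylbenzoate | Cc1cc(O)cc(O)c1C(=O)OCc1ccccc1 | intermediate
20 | 4-{[2,4-bis(benzyloxy)-5-methoxy-6-methylbenzoyl]oxy}-2-hydroxy-6-methylbenzoic trifluoroacetic anhydride (not isolated) | Cc1cc(OC(=O)c2c(C)c(OC)c(OCc3ccccc3)cc2OCc2ccccc2)cc(O)c1C(=O)OC(=O)C(F)(F)F | intermediate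
21 | benzyl 4-({4-[(2,4-bis(benzyloxy)-5-methoxy-6-methylbenzoyl)oxy]-2-hydroxy-6-methylbenzoyl}oxy)-2-hydroxy-6-methylbenzoate | Cc1cc(OC(=O)c2c(C)cc(OC(=O)c3c(C)c(OC)c(OCc4ccccc4)cc3OCc3ccccc3)cc2O)cc(O)c1C(=O)OCc1ccccc1 | intermediate
22 | 4-({4-[(2,4-dihydroxy-5-methoxy-6-methylbenzoyl)oxy]-2-hydroxy-6-methylbenzoyl}oxy)-2-hydroxy-6-methylbenzoic acid | COc1c(O)cc(O)c(C(=O)Oc2cc(C)c(C(=O)Oc3cc(C)c(C(=O)O)c(O)c3)c(O)c2)c1C | target

**Step count**

Total: 13 steps. Longest linear sequence: 11 steps (steps 1, 3, 4, 5, 6, 7, 8, 9, 10, 12, 13, from methyl acetoacetate); steps 2 and 11 are side branches.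

**Steps most likely to fail**

Step 5. The danger is erosion of the C5 methoxy group during halogenative aromatization. Bromination at C5 could be followed by demethylation of the resulting bromo ether by bromide, or acid could promote loss of methanol; over-bromination is a further risk. The fallback dehydrogenates by hydride abstraction without halogen or acid. It sets out from 9, which is silylated with Me3SiOTf/Et3N in CH2Cl2 to methyl 5-methoxy-6-methyl-2,4-bis(trimethylsilyloxy)cyclohexa-1,3-diene-1-carboxylate F1. The cyclohexadiene is oxidized with DDQ in dioxane at rt to methyl 5-methoxy-6-methyl-2,4-bis(trimethylsilyloxy)benzoate F2. Desilylation with dilute HCl in THF returns to the route at 11, so step 6 is not needed.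

Step 4. Chain cleavage may outrun ring closure: methoxide can attack the acetyl ketone (retro-Claisen deacetylation), or the chain can fragment by retro-Michael reaction before the minor methyl ketone enolate cyclizes. The fallback activates the acyl acceptor so that closure runs cold with a non-nucleophilic base. Methoxyacetyl chloride and phenol (pyridine, CH2Cl2) give phenyl methoxyacetate F3, which is converted with LiN(iPr)2/Me3SiCl into [(2-methoxy-1-phenoxyethenyl)oxy]trimethylsilane F4. Setting out from 3, Sc(OTf)3-catalysed Mukaiyama–Michael addition of this acetal should give, through the trimethylsilyl enol ether dimethyl-type adduct 1-methyl 5-phenyl 4-methoxy-3-methyl-2-[1-(trimethylsilyloxy)ethylidene]pentanedioate F5 and acidic work-up, 1-methyl 5-phenyl 2-acetyl-4-methoxy-3-methylpentanedioate F6. Treatment with LiN(SiMe3)2 (2.2 equiv) in THF at −78 → 0 °C closes the same C3–C4 bond with phenoxide as leaving group, and acidification returns to the route at 9.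

Step 10. Hypochlorous acid or chlorine dioxide formed during the chlorite oxidation may chlorinate the electron-rich rings (C3 of ring A, positions ortho to the ring B phenol) if scavenging is incomplete. The fallback avoids an aldehyde oxidation by bringing ring B in at the acid oxidation level. Orsellinic acid 18 is alkylated with allyl bromide/KHCO3 in DMF to allyl 2,4-dihydroxy-6-methylbenzoate F7. Setting out from 13, coupling with (CF3CO)2O in toluene through 15 should give allyl 4-{[2,4-bis(benzyloxy)-5-methoxy-6-methylbenzoyl]oxy}-2-hydroxy-6-methylbenzoate F8. Deallylation with Pd(PPh3)4 (zerovalent palladium) and p-TolSO2Na in THF/MeOH returns to the route at 17.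

**Further compounds**

F1 | step 5 | methyl 5-methoxy-6-methyl-2,4-bis(trimethylsilyloxy)cyclohexa-1,3-diene-1-carboxylate | COC1C(C)C(C(=O)OC)=C(O[Si](C)(C)C)C=C1O[Si](C)(C)C
F2 | step 5 | methyl 5-methoxy-6-methyl-2,4-bis(trimethylsilyloxy)benzoate | COC(=O)c1c(C)c(OC)c(O[Si](C)(C)C)cc1O[Si](C)(C)C
F3 | step 4 | phenyl methoxyacetate | COCC(=O)Oc1ccccc1
F4 | step 4 | [(2-methoxy-1-phenoxyethenyl)oxy]trimethylsilane | COC=C(Oc1ccccc1)O[Si](C)(C)C
F5 | step 4 | 1-methyl 5-phenyl 4-methoxy-3-methyl-2-[1-(trimethylsilyloxy)ethylidene]pentanedioate | COC(C(=O)Oc1ccccc1)C(C)C(C(=O)OC)=C(C)O[Si](C)(C)C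
F6 | step 4 | 1-methyl 5-phenyl 2-acetyl-4-methoxy-3-methylpentanedioate | COC(C(=O)Oc1ccccc1)C(C)C(C(C)=O)C(=O)OC
F7 | step 10 | allyl 2,4-dihydroxy-6-methylbenzoate | Cc1cc(O)cc(O)c1C(=O)OCC=C
F8 | step 10 | allyl 4-{[2,4-bis(benzyloxy)-5-methoxy-6-methylbenzoyl]oxy}-2-hydroxy-6-methylbenzoate | Cc1cc(OC(=O)c2c(C)c(OC)c(OCc3ccccc3)cc2OCc2ccccc2)cc(O)c1C(=O)OCC=C
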